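**Retrosynthetic overview** (numbers as in the forward route)
1. 8 ⇐ 7: biomimetic ene-reduction of the α-allyl enone C=C of racemic dienone 7, run as an enzymatic kinetic resolution (C4 fixed by selection, C6 by protonation).
2. 7 ⇐ 2 × 5: biomimetic oxidative O–C4′ phenol coupling; one molecule of 5 is dearomatised to the cyclohexadienone mixed ketal, the other becomes the aryloxy group.
3. 5 ⇐ 3 ⇐ 1 + 2: aromatic Claisen rearrangement, then O-allylation.
4. Ring order: both six-membered rings come from the benzene ring of 1; the carbocycle of 8 is created by dearomatisation (step 3) and adjusted by reduction (step 4).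

Assumption: the plant makes this compound by oxidative O–C coupling of two molecules of 2-allyl-4,5-dimethoxyphenol followed by reduction of one dienone C=C. The target is read as (4R,6S), with the 6-allyl group cis to the 4-aryloxy group (numbering of 8: C1 = C=O, C3 = C–OMe, C4 = ketal carbon, C6 = CH–allyl; C2/C3 of 7 become C6/C5 of 8).

Handling note: 7 and 8 lose ArOH and re-aromatise under acid, and 8 can epimerise at C6 under base. Work-ups are kept near neutral and chromatography is done on Et3N-deactivated silica.

**Step 1**
Reactants: 1 3,4-dimethoxyphenol; 2 allyl bromide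
Product: 3 4-(allyloxy)-1,2-dimethoxybenzene
Conditions: K2CO3 (1.5 equiv), acetone, reflux
Reagents that add atoms: allyl bromide (compound 2), C=CCBr
Why: Williamson ether synthesis (SN2 of the potassium phenoxide on allyl bromide), with no stereocentre formed.

**Step 2**
Reactants: 3 4-(allyloxy)-1,2-dimethoxybenzene
Product: 5 2-allyl-4,5-dimethoxyphenol, via ortho-dienone 4 (not isolated)
Conditions: PhNEt2, 200 °C, argon
Reagents that add atoms: none
Why: Aromatic Claisen rearrangement ([3,3]-sigmatropic shift) to the unhindered ortho position para to the 3-OMe group gives dienone 4, which tautomerises to phenol 5, while the minor 2-allyl-3,4-dimethoxy isomer from migration to the crowded ortho position is removed by chromatography and no stereocentre survives.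

**Step 3**
Reactants: 5 2-allyl-4,5-dimethoxyphenol (two molecules)
Product: 7 rac-2-allyl-4-(2-allyl-4,5-dimethoxyphenoxy)-4,5-dimethoxycyclohexa-2,5-dien-1-one, via aryloxy-λ3-iodane 6 (not isolated)
Conditions: PhI(OAc)2 (0.5 equiv, slow addition), 4 Å MS, CH2Cl2 (0.3 M in 5), −40 → 0 °C; aq. NaHCO3 quench
Reagents that add atoms: none
Why: Proposed new method: ligand exchange on iodine(III) gives aryloxy-iodane 6, whose para carbon (the position best able to carry positive charge because of its OMe group) is attacked by the phenolic oxygen of a second molecule of 5 with loss of PhI and acetate, which is the two-electron laboratory counterpart of the biosynthetic O–C4′ phenol coupling and creates the cyclohexadienone ring with the mixed-ketal carbon C4 as a racemate, the closest known reaction types being PhI(OAc)2/alcohol oxidation of 4-methoxyphenols to para-quinone monoketals and Tl(III)- or anode-mediated phenol oxidation with phenol O-trapping as used for diaryl ethers.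

**Step 4**
Reactants: 7 rac-2-allyl-4-(2-allyl-4,5-dimethoxyphenoxy)-4,5-dimethoxycyclohexa-2,5-dien-1-one
Product: 8 (4R,6S)-6-allyl-4-(2-allyl-4,5-dimethoxyphenoxy)-3,4-dimethoxycyclohex-2-en-1-one
Conditions: ene-reductase (Old Yellow Enzyme family; hit chosen from a small panel that includes stereocomplementary OYE1 W116 variants), NADP+ (cat.), glucose dehydrogenase, D-glucose (0.6 equiv), KPi buffer pH 7.0/DMSO 9:1, 25 °C, stopped at ca. 50 % conversion
Reagents that add atoms: none
Why: Proposed new method: the ene-reductase passes hydride from FMNH2 to C3 of 7 (the β-carbon of the α-allyl enone, the only C=C it can activate because the β-methoxy enone is a deactivated vinylogous ester and the allyl groups are unactivated) and a proton from the active-site tyrosine to C2 on the opposite face, which sets C6 of 8 as S under enzyme control, while its discrimination between the OMe and OAr groups on the quaternary carbon lets it consume only (R)-7 in a kinetic resolution that fixes C4 as R, the closest known reaction types being OYE reductions of 2-alkylcyclohex-2-enones and OYE desymmetrisations of 4,4-disubstituted cyclohexa-2,5-dienones.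

The ee of 8 is checked by chiral HPLC and the cis relationship by NOE. If the enzyme also reduces (S)-7 with the same sense at the α-carbon, the product is the (4S,6S) diastereomer, which is removed on silica and does not lower the ee of 8.

**Compound list**
1 | 3,4-dimethoxyphenol | COc1ccc(O)cc1OC | starting material
2 | allyl bromide | C=CCBr | starting material
3 | 4-(allyloxy)-1,2-dimethoxybenzene | C=CCOc1ccc(OC)c(OC)c1 | intermediate
4 | 6-allyl-3,4-dimethoxycyclohexa-2,4-dien-1-one (racemic, transient Claisen dienone) | C=CCC1C=C(OC)C(OC)=CC1=O | intermediate
5 | 2-allyl-4,5-dimethoxyphenol | C=CCc1cc(OC)c(OC)cc1O | intermediate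
6 | acetoxy(2-allyl-4,5-dimethoxyphenoxy)(phenyl)-λ3-iodane | C=CCc1cc(OC)c(OC)cc1OI(OC(C)=O)c1ccccc1 | intermediate
7 | rac-2-allyl-4-(2-allyl-4,5-dimethoxyphenoxy)-4,5-dimethoxycyclohexa-2,5-dien-1-one (both enantiomers at C4) | C=CCc1cc(OC)c(OC)cc1OC1(OC)C=C(CC=C)C(=O)C=C1OC | intermediate
8 | (4R,6S)-6-allyl-4-(2-allyl-4,5-dimethoxyphenoxy)-3,4-dimethoxycyclohex-2-en-1-one | C=CCc1cc(OC)c(OC)cc1O[C@]1(OC)C[C@H](CC=C)C(=O)C=C1OC | target

**Totals**
Total step count: 4. Longest linear sequence: 4 steps (1 → 3 → 5 → 7 → 8). Step 4 is a resolution, so its yield is at most 50 %. The recovered (S)-enantiomer of 7 can be cleaved reductively (Zn, AcOH) to two molecules of 5 and recycled.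

**Steps most likely to fail, with fallbacks**

Step 3 (most risky). The phenol can attack through carbon (C6) and give biaryls, acetate or water can trap the cation and lead to the quinone, and the mixed aryl ketal is acid-labile. The fallback sets out from 5 and comes back at 7, and replaces the direct coupling by a ketal exchange. One portion of 5 is oxidised with PhI(OAc)2 in MeOH at 0 °C to the dimethyl ketal 2-allyl-4,4,5-trimethoxycyclohexa-2,5-dien-1-one F1, which is standard quinone monoketal formation. A second portion is silylated (TMSCl, Et3N, CH2Cl2) to (2-allyl-4,5-dimethoxyphenoxy)trimethylsilane F2. The two are joined by Noyori-type transketalisation (TMSOTf 5 mol %, CH2Cl2, −78 °C, pyridine quench). F1 loses one methoxy group to give the same oxocarbenium ion as in step 3, now without oxidant, acetate or free phenol, and the silyl ether delivers its oxygen to C4 to give 7.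

Step 4. The enzyme may not accept the bulky substrate, may not distinguish the enantiomers of 7, or reduced flavin may cleave the quinol ether back to 5. The fallback sets out from 7 and comes back at 8, and uses a copper hydride kinetic resolution instead. Cu(OAc)2 (5 mol %), DTBM-SEGPHOS (the enantiomer matched to (R)-7, found by trial), PhMe2SiH (0.55 equiv), toluene, −40 °C deliver hydride to C3 of (R)-7 only. This gives {[(4R)-2-allyl-4-(2-allyl-4,5-dimethoxyphenoxy)-4,5-dimethoxycyclohexa-1,5-dien-1-yl]oxy}dimethyl(phenyl)silane F3, which is separated from unreacted (S)-7. Protodesilylation at −78 °C (TBAF buffered with AcOH, THF) then puts the proton on the face anti to the bulky aryloxy group and gives 8. A C6 epimer, if formed, is a diastereomer and is removed on silica.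

Step 2. The Claisen rearrangement can give a sizeable amount of the 2-allyl-3,4-dimethoxy regioisomer, which is hard to separate. The fallback sets out from 1 and comes back at 5, and fixes the regiochemistry by bromination. NBS (1.0 equiv, MeCN, 0 °C) brominates 1 ortho to OH and para to the 3-OMe group to give 2-bromo-4,5-dimethoxyphenol F4. Suzuki–Miyaura allylation (allylboronic acid pinacol ester, Pd(OAc)2/SPhos, K3PO4, THF/H2O, 60 °C) then gives 5, and compounds 2–4 are no longer needed.

**Further compounds**
F1 | step 3 | 2-allyl-4,4,5-trimethoxycyclohexa-2,5-dien-1-one | C=CCC1=CC(OC)(OC)C(OC)=CC1=O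
F2 | step 3 | (2-allyl-4,5-dimethoxyphenoxy)trimethylsilane | C=CCc1cc(OC)c(OC)cc1O[Si](C)(C)C
F3 | step 4 | {[(4R)-2-allyl-4-(2-allyl-4,5-dimethoxyphenoxy)-4,5-dimethoxycyclohexa-1,5-dien-1-yl]oxy}dimethyl(phenyl)silane | C=CCc1cc(OC)c(OC)cc1O[C@]1(OC)CC(CC=C)=C(O[Si](C)(C)c2ccccc2)C=C1OC
F4 | step 2 | 2-bromo-4,5-dimethoxyphenol | COc1cc(O)c(Br)cc1OC
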